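**Retrosynthetic overview**
- Last disconnection: the two N-Boc groups (indole N1 and pyrrole N1) of the fully assembled, doubly brominated skeleton.
- Key disconnection: the oxazole C2–pyrrole C2 bond, giving N-Boc 5-(6-bromo-4-methoxyindol-3-yl)oxazole (free C2–H) and N-Boc-2-bromo-5-iodopyrrole. The forward step is a one-pot C2–H zincation and iodide-selective Negishi coupling, with both bromine atoms already in place.
- Enabling feature: the oxazole C2–H sits between ring O1 and ring N3 and is the most acidic C–H of the indolyl-oxazole. A mild zinc amide therefore metalates only there, and the C–Zn bond keeps the oxazole ring closed. On the pyrrole, C5–I versus C2–Br (and indole C6–Br) tells palladium where to insert.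
- Oxazole ring: van Leusen annulation of TosMIC onto 6-bromo-4-methoxyindole-3-carbaldehyde, itself from Vilsmeier formylation of the purchased indole. The pyrrole is bought as N-Boc-pyrrole, dibrominated symmetrically, then desymmetrised by one Br→Li→I exchange.
- Ring order: indole (bought), oxazole (built in step 2), pyrrole (bought, joined in the key step).

Key step: step 6

Remark: the target is planar and has no stereogenic element, so no stereocontrol is needed and all SMILES carry no stereodescriptors; 6-bromo-4-methoxy-1H-indole, TosMIC and N-Boc-pyrrole are taken as purchasable.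

**Step 1**
Reactants: 1 6-bromo-4-methoxy-1H-indole
Product: 3 6-bromo-4-methoxy-1H-indole-3-carbaldehyde, via iminium chloride 2 (not isolated)
Conditions: POCl3, DMF, 0 °C to 35 °C; then aq. NaOH
Reagents that add atoms: N,N-dimethylformamide CN(C)C=O; water O
Why: Vilsmeier–Haack formylation, in which the chloroiminium ion attacks the enamine-like C3 of the indole (its most nucleophilic carbon) and aqueous base hydrolyses iminium salt 2 to the aldehyde, the aryl bromide and methyl ether being inert.

**Step 2**
Reactants: 3 6-bromo-4-methoxy-1H-indole-3-carbaldehyde; 4 p-toluenesulfonylmethyl isocyanide (TosMIC)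
Product: 6 5-(6-bromo-4-methoxy-1H-indol-3-yl)-1,3-oxazole, via 4-tosyl-2-oxazoline 5 (not isolated)
Conditions: K2CO3, MeOH, reflux
Reagents that add atoms: none
Why: van Leusen oxazole synthesis, in which deprotonated TosMIC adds to the aldehyde, the alkoxide closes onto the isocyanide carbon to give oxazoline 5, and loss of p-toluenesulfinate aromatises the oxazole with the indolyl group at C5; the reaction type tolerates N-unprotected indole-3-carbaldehydes.

**Step 3**
Reactants: 6 5-(6-bromo-4-methoxy-1H-indol-3-yl)-1,3-oxazole
Product: 7 tert-butyl 6-bromo-4-methoxy-3-(1,3-oxazol-5-yl)-1H-indole-1-carboxylate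
Conditions: Boc2O, DMAP (cat.), MeCN, 25 °C
Reagents that add atoms: di-tert-butyl dicarbonate CC(C)(C)OC(=O)OC(=O)OC(C)(C)C
Why: DMAP-catalysed N-acylation (Boc protection) masks the only acidic N–H before the metalation and tempers the electron-rich indole, while the weakly basic oxazole nitrogen does not retain an acyl group.

**Step 4**
Reactants: 8 tert-butyl 1H-pyrrole-1-carboxylate
Product: 9 tert-butyl 2,5-dibromo-1H-pyrrole-1-carboxylate
Conditions: NBS (2.0 equiv), THF, −78 °C to rt
Reagents that add atoms: N-bromosuccinimide O=C1CCC(=O)N1Br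
Why: electrophilic aromatic bromination, in which the two α-positions of the N-acylpyrrole are the most reactive and are brominated in turn, giving the symmetric 2,5-dibromide that fixes the later 2,5-relationship of bromine and oxazole.

**Step 5**
Reactants: 9 tert-butyl 2,5-dibromo-1H-pyrrole-1-carboxylate
Product: 11 tert-butyl 2-bromo-5-iodo-1H-pyrrole-1-carboxylate, via lithiopyrrole 10 (not isolated)
Conditions: n-BuLi (1.0 equiv), THF, −78 °C; then I2, −78 °C
Reagents that add atoms: iodine II
Why: bromine–lithium exchange with one equivalent of n-BuLi gives the carbamate-stabilised α-lithio species 10 (a second exchange on the anionic ring is slower and −78 °C suppresses N-to-C migration of the Boc group), and iodinolysis places iodine at that carbon.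

**Step 6**
Reactants: 7 tert-butyl 6-bromo-4-methoxy-3-(1,3-oxazol-5-yl)-1H-indole-1-carboxylate; 11 tert-butyl 2-bromo-5-iodo-1H-pyrrole-1-carboxylate
Product: 13 tert-butyl 6-bromo-3-{2-[5-bromo-1-(tert-butoxycarbonyl)-1H-pyrrol-2-yl]-1,3-oxazol-5-yl}-4-methoxy-1H-indole-1-carboxylate, via oxazol-2-ylzinc chloride 12 (not isolated)
Conditions: TMPZnCl·LiCl (1.2 equiv), THF, 25 °C; then 11, Pd(dba)2 (cat.), P(2-furyl)3 (cat.), THF, 25–40 °C
Reagents that add atoms: none
Why: TMPZnCl·LiCl removes the oxazole C2–H of 7 (the C–H between O1 and N3) to give the ring-closed C2-zinc species 12; Pd(0) then inserts into the C–I bond of 11, and transmetalation from zinc followed by reductive elimination forms the oxazole C2–pyrrole C2 bond. The closest known reaction type is C2 metalation of oxazoles with a TMP-zinc amide followed by Pd-catalysed Negishi coupling with aryl iodides, in effect a C–H heteroarylation. No ring is closed and no stereocentre is formed. Three selectivities are needed: the site of metalation is secured by the much higher acidity of the oxazole C2–H over indole C2–H, C5–H, C7–H and oxazole C4–H and by the mildness of the zinc amide, which also leaves both carbamates and the C–Br bond untouched; ring integrity is secured by the covalent C–Zn bond, which does not open to the isocyano enolate as the lithium species does, so coupling occurs at C2 and not at C4; halide discrimination is secured by oxidative addition into C–I at 25–40 °C with a triarylphosphine-type catalyst, under which indole C6–Br and pyrrole C5–Br should remain intact. The step delivers the complete indole–oxazole–pyrrole skeleton with both bromine atoms in their final positions, so no late electrophilic bromination has to distinguish the pyrrole from the indole.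

**Step 7**
Reactants: 13 tert-butyl 6-bromo-3-{2-[5-bromo-1-(tert-butoxycarbonyl)-1H-pyrrol-2-yl]-1,3-oxazol-5-yl}-4-methoxy-1H-indole-1-carboxylate
Product: 14 6-bromo-3-[2-(5-bromo-1H-pyrrol-2-yl)-1,3-oxazol-5-yl]-4-methoxy-1H-indole (target CNP0145233.0)
Conditions: K2CO3, MeOH/THF, 25–45 °C
Reagents that add atoms: none
Why: base-mediated methanolysis of the two N-Boc groups, which are unusually electrophilic carbamates because each nitrogen lone pair belongs to an aromatic sextet, while the aryl bromide, bromopyrrole, oxazole and methyl ether are stable to carbonate in methanol.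

**Compound list**
1 | 6-bromo-4-methoxy-1H-indole | COc1cc(Br)cc2[nH]ccc12 | starting material
2 | N-[(6-bromo-4-methoxy-1H-indol-3-yl)methylidene]-N-methylmethanaminium chloride | COc1cc(Br)cc2[nH]cc(C=[N+](C)C)c12.[Cl-] | intermediate
3 | 6-bromo-4-methoxy-1H-indole-3-carbaldehyde | COc1cc(Br)cc2[nH]cc(C=O)c12 | intermediate
4 | p-toluenesulfonylmethyl isocyanide (TosMIC) | [C-]#[N+]CS(=O)(=O)c1ccc(C)cc1 | starting material
5 | 5-(6-bromo-4-methoxy-1H-indol-3-yl)-4-tosyl-4,5-dihydro-1,3-oxazole (racemic, relative configuration not defined, both centres lost on elimination) | COc1cc(Br)cc2[nH]cc(C3OC=NC3S(=O)(=O)c3ccc(C)cc3)c12 | intermediate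
6 | 5-(6-bromo-4-methoxy-1H-indol-3-yl)-1,3-oxazole | COc1cc(Br)cc2[nH]cc(-c3cnco3)c12 | intermediate
7 | tert-butyl 6-bromo-4-methoxy-3-(1,3-oxazol-5-yl)-1H-indole-1-carboxylate | COc1cc(Br)cc2n(C(=O)OC(C)(C)C)cc(-c3cnco3)c12 | intermediate
8 | tert-butyl 1H-pyrrole-1-carboxylate | CC(C)(C)OC(=O)n1cccc1 | starting material
9 | tert-butyl 2,5-dibromo-1H-pyrrole-1-carboxylate | CC(C)(C)OC(=O)n1c(Br)ccc1Br | intermediate
10 | tert-butyl 2-bromo-5-lithio-1H-pyrrole-1-carboxylate | CC(C)(C)OC(=O)n1c(Br)ccc1[Li] | intermediate
11 | tert-butyl 2-bromo-5-iodo-1H-pyrrole-1-carboxylate | CC(C)(C)OC(=O)n1c(Br)ccc1I | intermediate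
12 | {5-[6-bromo-1-(tert-butoxycarbonyl)-4-methoxy-1H-indol-3-yl]-1,3-oxazol-2-yl}zinc chloride (LiCl complex in THF) | COc1cc(Br)cc2n(C(=O)OC(C)(C)C)cc(-c3cnc([Zn]Cl)o3)c12 | intermediate
13 | tert-butyl 6-bromo-3-{2-[5-bromo-1-(tert-butoxycarbonyl)-1H-pyrrol-2-yl]-1,3-oxazol-5-yl}-4-methoxy-1H-indole-1-carboxylate | COc1cc(Br)cc2n(C(=O)OC(C)(C)C)cc(-c3cnc(-c4ccc(Br)n4C(=O)OC(C)(C)C)o3)c12 | intermediate
14 | 6-bromo-3-[2-(5-bromo-1H-pyrrol-2-yl)-1,3-oxazol-5-yl]-4-methoxy-1H-indole | COc1cc(Br)cc2[nH]cc(-c3cnc(-c4ccc(Br)[nH]4)o3)c12 | target

**Step count**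
Total steps: 7. Longest linear sequence: 5 steps (steps 1, 2, 3, 6, 7, from 1 to 14); the pyrrole branch (steps 4 and 5) joins at step 6.

**Steps most likely to fail, with fallbacks**

Step 6. The risks are incomplete C2 zincation, or slow transmetalation of the oxazolylzinc during which palladium begins to insert into C–Br bonds and causes oligomerisation, or protodezincation before coupling. The fallback reverses the polarity of the two partners; it sets out from 7 (with 9 for the partner) and returns at 13. Deprotonation of 7 with LiHMDS in THF at −78 °C (no polar cosolvent) and quenching with iodine should give tert-butyl 6-bromo-3-(2-iodo-1,3-oxazol-5-yl)-4-methoxy-1H-indole-1-carboxylate F1. In a second flask 9 is converted with n-BuLi at −78 °C into 10 and transmetalated with ZnCl2 to [5-bromo-1-(tert-butoxycarbonyl)-1H-pyrrol-2-yl]zinc chloride F2. F2 is coupled with F1 under Pd(PPh3)4 in THF at 25 °C; oxidative addition into the oxazole C2–I bond is far faster than into any C–Br bond, and the Negishi product is 13.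

Step 5. The risks are loss of mono-selectivity in the halogen–metal exchange, migration of the Boc group onto the lithiated carbon, or butylation of the anion by the butyl bromide formed. The fallback uses only electrophilic halogenation; it sets out from 8 and returns at 11. One equivalent of NBS in THF at −78 °C should give tert-butyl 2-bromo-1H-pyrrole-1-carboxylate F3. N-Iodosuccinimide in DMF (catalytic TFA if needed) at 0 °C should then iodinate the remaining free α-position to give 11.

Step 2. The risk is slow addition of the TosMIC anion to a carbonyl that is deactivated by the indole nitrogen lone pair (more so once N–H is deprotonated) and crowded by the peri-methoxy group, so that TosMIC is consumed by methanolysis instead. The fallback attaches a preformed oxazole by cross-coupling; it sets out from 1 and returns at 7, bypassing steps 1–3. Iodination of 1 with I2/KOH in DMF should give 6-bromo-3-iodo-4-methoxy-1H-indole F4, which is protected at once with Boc2O/DMAP to give tert-butyl 6-bromo-3-iodo-4-methoxy-1H-indole-1-carboxylate F5. Suzuki–Miyaura coupling of F5 with purchased 2-(triisopropylsilyl)-1,3-oxazol-5-ylboronic acid pinacol ester (Pd(dppf)Cl2, K3PO4, dioxane/water, 60 °C, C–I reacting before C–Br) should give tert-butyl 6-bromo-4-methoxy-3-[2-(triisopropylsilyl)-1,3-oxazol-5-yl]-1H-indole-1-carboxylate F6. TBAF in THF at 0 °C then removes the C2 silyl group to give 7; should the indole Boc group be lost as well, the material re-enters at 6.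

**Further compounds**
F1 | step 6 | tert-butyl 6-bromo-3-(2-iodo-1,3-oxazol-5-yl)-4-methoxy-1H-indole-1-carboxylate | COc1cc(Br)cc2n(C(=O)OC(C)(C)C)cc(-c3cnc(I)o3)c12
F2 | step 6 | [5-bromo-1-(tert-butoxycarbonyl)-1H-pyrrol-2-yl]zinc chloride | CC(C)(C)OC(=O)n1c(Br)ccc1[Zn]Cl
F3 | step 5 | tert-butyl 2-bromo-1H-pyrrole-1-carboxylate | CC(C)(C)OC(=O)n1cccc1Br
F4 | step 2 | 6-bromo-3-iodo-4-methoxy-1H-indole | COc1cc(Br)cc2[nH]cc(I)c12
F5 | step 2 | tert-butyl 6-bromo-3-iodo-4-methoxy-1H-indole-1-carboxylate | COc1cc(Br)cc2n(C(=O)OC(C)(C)C)cc(I)c12
F6 | step 2 | tert-butyl 6-bromo-4-methoxy-3-[2-(triisopropylsilyl)-1,3-oxazol-5-yl]-1H-indole-1-carboxylate | COc1cc(Br)cc2n(C(=O)OC(C)(C)C)cc(-c3cnc([Si](C(C)C)(C(C)C)C(C)C)o3)c12
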